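If D in the flask turns over at the pace that D showed in the blue run, Z at 20 h can be bracketed from the loading of D and the time.

- blue: J 0.35 M (in portions, 2); L 0.50 equiv; D 27 mol%; run made earlier; portions every 2.0 h
- flask: J 0.35 M (in portions, 2); L 0.500 equiv; D 19 mol%; time 20 h; the portions of J follow each other after 2.0 h, the first at the start

blue run (percent of the J charged)

| time / h | Z / % | X / % |
|---|---|---|
| 2.50 | 6.4 | 5.3 |
| 5.00 | 15.6 | 15.0 |
| 6.00 | 19.1 | 16.8 |
| 10.0 | 33.7 | 21.8 |
| 12.0 | 40.6 | 23.6 |
| 15.0 | 50.0 | 23.9 |

(standard deviation of a reading: 0.3 percentage points)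

- percentages count the J that a species holds: one X counts as two
- what may be going on: 2 J -> X; E -> D + Z; J + D <-> E; G -> D + Q; L + D <-> G
- no earlier run changes the charge of D; that part of a forecast is a guess

1. concentration of Z at 20 h, in M
2. concentration of X at 20 h, in M
3. concentration of J at 20 h, in M
4. concentration of E at 20 h, in M

Suppose that D stands mainly as E, the resting state of the catalyst, and that Z comes from E. Define the turnover pace T as the Z made per hour for each D charged. Between 2.50 h and 10.0 h, the readings of the blue run put T at 0.135 h⁻¹. Held for 20 h on the flask's 19 mol% of D, this pace gives an estimate of 0.179 M of Z, the upper end of this bracket.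

The lower end comes from the last blue stretch, from 12.0 h to 15.0 h. In the blue run, the share of the J charged that is not yet in Z or X has fallen from 44.5% at 10.0 h to 26.1% at 15.0 h. The pace on that last stretch reads 0.116 h⁻¹, which, held for 20 h, gives the flask an estimate of 0.154 M of Z.

The forecast, made by stepping the flask by hand and not from this bracket, judges of the blue run that “the catalyst is nearly saturated”. It gives 0.17 M of Z, inside the bracket, with 0.055 M of X, 0.027 M of J and 0.043 M of E.

The flask gives 0.164 M of Z, 0.0588 M of X, 0.0307 M of J and 0.0375 M of E, so its Z lies inside the bracket.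

    2 J → X (k = 0.170 M⁻¹ h⁻¹)
    E → D + Z (k = 0.170 h⁻¹)
    J + D ⇌ E (K = 210 M⁻¹, k = 6.30 M⁻¹ h⁻¹)
    G → D + Q (k = 17.0 h⁻¹)
    L + D ⇌ G (K = 30.0 M⁻¹, k = 2.00 M⁻¹ h⁻¹)

Over 20 h, D in the flask averaged a pace of 0.123 h⁻¹, less than T. At that time 8.8% of the charged J remained unbound in the flask. In the neighbouring flask with 4.8 mol% of D, T gives 0.0453 M of Z at 20 h, and that flask holds 0.0453 M.

The numbers in the tables are simulated for an exercise, and the scatter is random.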